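(The readings are simulated for substances that don't exist; noise was put on by code.)

| setting | autumn | flask |
|---|---|---|
| substrate | 0.80 M | 0.80 M |
| coupling partner | 1.2 M | 2.40 M |
| capture agent | 0.040 M | 0.0400 M |
| remark | run made earlier |  |
| time |  | 8.0 h |

autumn run (percent of the substrate charged)

| time / h | first product / % | double product / % |
|---|---|---|
| 0.333 | 11.5 | 1.8 |
| 1.00 | 28.3 | 0.7 |
| 2.00 | 42.7 | 0.5 |
| 3.00 | 52.6 | 3.2 |
| 4.00 | 59.1 | 3.9 |
| 5.00 | 63.2 | 4.0 |
| 6.00 | 65.6 | 7.2 |

(standard deviation of a reading: 1 percentage point)



* equivalents of coupling partner to substrate, everything else as given, that leave most first product at 8.0 h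
* the amount of first product then, in percent of the substrate charged
* the amount of first product with the amounts as given

What remains of the substrate shows how far a flask has gone. The exposure, the natural logarithm of charged over remaining [substrate], counts substrate lifetimes passed. In the autumn run 63.0% of the substrate had coupled at 4.00 h, and the second-order integrated law turns that reading into k = 0.281 L mol⁻¹ h⁻¹.

The bench rule treats an excess of partner as pseudo-first-order: the lifetime is 1.48 h at the charged 2.40 M, so 8.0 h holds 5.40 lifetimes. But the substrate can claim a third of the partner charge, so [coupling partner] falls and the rule overstates. The second-order law, with partner consumed, gives this reckoning's exposure for the flask, 3.99, which is lower.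

The forecast places the peak of first product at exposure 2.5, for a selectivity factor near 0.1, and its own figure for this flask is 3.9, against 3.99 in the reckoning here. This reckoning therefore puts the flask past that peak. The forecast gives 2.1 equiv (1.7 equiv to 2.7 equiv) as best, with 77% (72% to 83%) there, and 72% (64% to 79%) as charged: “The maximum is broad”.

The flask gives 2.14 equiv as best, 74.0% there and 69.4% as charged.

    substrate + coupling partner → first product (k = 0.330 L mol⁻¹ h⁻¹)
    coupling partner + first product → double product (k = 0.0410 L mol⁻¹ h⁻¹)
    coupling partner → decomposed reagent (k = 0.0440 h⁻¹)
    first product + capture agent → trapped intermediate (k = 0.0200 L mol⁻¹ h⁻¹)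

The flask also holds 0.484 M of decomposed reagent, a species absent from the exposure reckoned above. The remaining substrate of the flask, 2.6%, reads as exposure 3.65 against 3.99, still above the forecast's peak. First product below 64% in this flask would make the forecast wrong: the result stands 5.4 percentage points above that end, and reading at 10.7 h moves first product by 5 points.

The neighbouring flask with 0.96 M of coupling partner reckons to exposure 1.28, short of the forecast's peak, with 27.8% of its substrate left. Computed, that flask keeps 30.9% of its substrate and holds 63.1% first product.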